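The numbers of this flask are assumed.

In a one-step world, starting material meets dissolved gas, becomes target, and the yield is a matter of waiting. This flask has a second exit.

solid substrate 0.20 M; gas phase 51 mM (held); time 40 min

    starting material + dissolved gas → target (k1 = 0.0471 /M/s)
    dissolved gas ⇌ dormant form (K2 = 6.5, k2 = 3.68 × 10⁻⁴ /s)
    gas phase ⇌ dissolved gas, rate k3*(csat - [dissolved gas]) (k3 = 0.00207 /s, csat = 51 mM)
    starting material → side product (k4 = 0.00174 /s)
    solid substrate ⇌ starting material, rate k5*(cs5 - [starting material]) while solid is left; crystals form when [starting material] > cs5 (cs5 = 0.091 M, k5 = 0.00583 /s)
    crystals ⇌ target, rate k6*(cs6 - [target]) while solid is left; crystals form when [target] > cs6 (cs6 = 0.099 M, k6 = 0.0342 /s)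

- target is meant together with its crystals
- solid, in amounts per volume of the solution: crystals, solid substrate
- at the start none of the gas is dissolved
- at the start none of the solid substrate is in solution
- run time (flask): 40 min

- blue: doubling the dissolution coefficient of step 5, all else as stated
- grey: doubling the saturation concentration of gas phase, all else as stated
- violet: doubling the solubility in step 5, all else as stated
- red: doubling the transfer coefficient of step 3, all else as stated

- how much target and crystals together there is at 40 min, in percent of the solid substrate charged
- the change that raises the amount of target and crystals together at 40 min, in percent of the solid substrate charged most ("none" if none brings more than 2 percentage points) (blue / grey / violet / red / none)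
- amount of target and crystals together at 40 min, in percent of the solid substrate charged, after blue

Will waiting help? I expect not. The half-life of starting material by decay alone, 6.6 min, is shorter than the run of 40 min. Dissolution into a solution kept empty could deliver 637 % in that time if the solid never ran out, more than the charge. So I expect a split, not a clock.

Which split? Per starting material, the rate constant of the reaction to target times c(dissolved gas) competes with the decay constant. So c(dissolved gas) is wanted.

What is c(dissolved gas)? First guess: the saturation value, 51 mM. Dissolution against both exits then gives c(starting material) = 0.0532 M. Put that into the gas balance, with the dormant form counted forward, and c(dissolved gas) = 0.0214 M, less than the guess. The guess was wrong.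

So go round again. c(starting material) becomes 0.0619 M and c(dissolved gas) 0.0197 M. The target share, the reaction to target divided by that reaction plus the decay, is 34.8 %, the selectivity in the usual term.

Where is this weak? The gas starts at none, so the early share is lower. Late, with less starting material drawing on it, the gas climbs, so the late share is higher. I bet that these cancel and commit to y = 34.8 %. That is 0.0696 M of target, under the solubility of 0.099 M, so I expect no crystals.

And the changes? The same reckoning gives blue 32.5 %, violet 25.6 %, red 43.5 % and grey 51.6 %. Grey stands higher than the others.

The forecast gives y = 35 %, best = grey and, after blue, 31 %, lower than my share. Of the choice it says: “Grey doubles the gas driving force”.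

The simulation gives y = 34.2 %, best = grey with a gain of 17 percentage points, and 32.0 % after blue.

So this flask ends as a split: side product holds 65.5 % at 40.0 min, and y still reads 34.4 % at 400 min. The neighbouring flask, the same charge read at 15 min, shows dissolved gas at 0.0196 M, beside my 0.0197 M. In that neighbouring flask, target and side product together hold 63.2 % of the charge. The target share puts 22.0 % of the charge in target there. Its simulated target is 20.1 %.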